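Numbering: C1 (=CHBr), C2, C3/C4 (epoxide), C5, C6/C7 (ring fusion), C8, C9, C10 (CHBr), C11 (CMe2). Ring A (C6 to C11) holds the oxygen-bearing quaternary C7 beside the fusion methine C6, trans-related, and C6 carries the arm C5–C4 of the oxepane (ring B). Cutting C6–C7 gives an acyclic C7 methyl ketone tethered through C8, C9, silyloxy-bearing C10 and quaternary C11 to an (E)-enoate (C6=C5–C4O2Me). One SmI2 ketyl–enoate cyclization closes ring A, forms C6–C7 and sets both fusion centres from the aldol-derived C10. Bromides, epoxide and the bromo enol ether oxepane follow.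

Key step: step 7

Remark (step 1): the D-valine-derived promoter is assumed to give the (S)-aldol, the usual sense for unbranched aldehydes; if the sense proves opposite, the L-valine-derived promoter is used.
Remark (C10): the silyloxy group of 9/10 and the bromine of the target have the same spatial orientation, so C10 is inverted twice after ring closure (oxidation/axial reduction, then SN2 bromination).

Step 1
Reactants: 1 pent-4-enal; 2 1-methoxy-2-methyl-1-(trimethylsilyloxy)prop-1-ene
Product: 3 methyl (3S)-3-hydroxy-2,2-dimethylhept-6-enoate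
Conditions: N-Ts-D-valine, BH3·THF, CH2Cl2, 0 °C → rt; then 1, 2, −78 °C; aqueous buffer work-up
Reagents that add atoms: none
Why: Oxazaborolidinone-promoted asymmetric Mukaiyama aldol (Kiyooka type), in which the boron Lewis acid binds the unbranched aldehyde and shields one carbonyl face from the tetrasubstituted ketene acetal, so that C10 should form as the (S)-carbinol, the only stereocentre brought in from outside.

Step 2
Reactants: 3 methyl (3S)-3-hydroxy-2,2-dimethylhept-6-enoate
Product: 4 methyl (3S)-3-[(tert-butyldimethylsilyl)oxy]-2,2-dimethylhept-6-enoate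
Conditions: TBSOTf, 2,6-lutidine, CH2Cl2, 0 °C
Reagents that add atoms: tert-butyldimethylsilyl triflate, CC(C)(C)[Si](C)(C)OS(=O)(=O)C(F)(F)F
Why: Silyl ether formation with the silyl triflate, which a neopentyl secondary alcohol requires, under a non-nucleophilic base that avoids retro-aldol cleavage.

Step 3
Reactants: 4 methyl (3S)-3-[(tert-butyldimethylsilyl)oxy]-2,2-dimethylhept-6-enoate
Product: 5 (3S)-3-[(tert-butyldimethylsilyl)oxy]-2,2-dimethylhept-6-en-1-ol
Conditions: DIBAL-H (2.5 equiv), CH2Cl2, −78 → 0 °C; Rochelle salt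
Reagents that add atoms: none
Why: Hydride reduction of the ester to the primary alcohol; full reduction followed by re-oxidation is preferred to a partial reduction, which is unreliable at a neopentyl ester.

Step 4
Reactants: 5 (3S)-3-[(tert-butyldimethylsilyl)oxy]-2,2-dimethylhept-6-en-1-ol
Product: 6 (3S)-3-[(tert-butyldimethylsilyl)oxy]-2,2-dimethylhept-6-enal
Conditions: Dess–Martin periodinane, CH2Cl2, rt
Reagents that add atoms: none
Why: Dess–Martin oxidation to an aldehyde that has no α-hydrogen and therefore can neither epimerise nor eliminate the β-silyloxy group.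

Step 5
Reactants: 6 (3S)-3-[(tert-butyldimethylsilyl)oxy]-2,2-dimethylhept-6-enal; 7 trimethyl phosphonoacetate
Product: 8 methyl (2E,5S)-5-[(tert-butyldimethylsilyl)oxy]-4,4-dimethylnona-2,8-dienoate
Conditions: 7, NaH, THF, 0 °C; then 6, 0 °C → rt
Reagents that add atoms: none
Why: Horner–Wadsworth–Emmons olefination, in which the stabilised phosphonate anion should give the (E)-enoate and the non-enolisable aldehyde leaves no side path.

Step 6
Reactants: 8 methyl (2E,5S)-5-[(tert-butyldimethylsilyl)oxy]-4,4-dimethylnona-2,8-dienoate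
Product: 9 methyl (2E,5S)-5-[(tert-butyldimethylsilyl)oxy]-4,4-dimethyl-8-oxonon-2-enoate
Conditions: PdCl2 (10 mol%), CuCl, O2 (1 atm), DMF/H2O 7:1, rt
Reagents that add atoms: water, O
Why: Tsuji–Wacker oxidation, in which Markovnikov oxypalladation of the terminal alkene gives the methyl ketone while the hindered, electron-poor enoate is not attacked.

Step 7
Reactants: 9 methyl (2E,5S)-5-[(tert-butyldimethylsilyl)oxy]-4,4-dimethyl-8-oxonon-2-enoate
Product: 10 methyl 2-[(1S,3S,6S)-3-[(tert-butyldimethylsilyl)oxy]-6-hydroxy-2,2,6-trimethylcyclohexyl]acetate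
Conditions: SmI2 (2.5 equiv), MeOH (4 equiv), THF, −78 → −20 °C
Reagents that add atoms: none
Why: SmI2 reduces the C7 ketone to a samarium(III) ketyl that adds to the enoate β-carbon C6, and a second electron gives the samarium enolate, which methanol protonates at C5. The closest known reaction type is the SmI2 ketyl–olefin reductive cyclization of keto enoates, which is well established for six-membered rings. Ring A (C6 to C11) closes in the 6-exo-trig mode. In the chair transition state the enoate arm on C6 and the C10 silyloxy group sit equatorial, which relays the C10 configuration to C6, and the bulky samarium-bound oxygen takes the equatorial site away from the electron-rich enoate, which sets C7 with its methyl axial and its oxygen trans to the C6 arm. The step needs this trans relation and the correct face relative to C10; dipole repulsion between ketyl and enoate, the size of the solvated samarium alkoxide and the equatorial preference of the silyloxy group should secure them, and the gem-dimethyl group at C11 should favour closure over simple reduction. The diastereomer from the other chair is removed by chromatography at this stage, because after oxidation of C10 it would become the enantiomer.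

Step 8
Reactants: 10 methyl 2-[(1S,3S,6S)-3-[(tert-butyldimethylsilyl)oxy]-6-hydroxy-2,2,6-trimethylcyclohexyl]acetate
Product: 11 (3aS,5S,7aS)-5-[(tert-butyldimethylsilyl)oxy]-4,4,7a-trimethylhexahydro-1-benzofuran-2(3H)-one
Conditions: t-BuOK (0.2 equiv), 5 Å MS, THF, 0 °C → rt
Reagents that add atoms: none
Why: Base-catalysed intramolecular transesterification (5-exo-trig lactonisation) to the trans-fused γ-lactone, the array found in sclareolide-type lactones, which masks the C7 hydroxyl and the ester, locks ring A in one chair and is made before desilylation so that the C10 oxygen cannot compete for the ester.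

Step 9
Reactants: 11 (3aS,5S,7aS)-5-[(tert-butyldimethylsilyl)oxy]-4,4,7a-trimethylhexahydro-1-benzofuran-2(3H)-one
Product: 12 (3aS,5S,7aS)-5-hydroxy-4,4,7a-trimethylhexahydro-1-benzofuran-2(3H)-one
Conditions: 48% aq. HF, MeCN, rt
Reagents that add atoms: none
Why: Fluoride-mediated cleavage of the hindered silyl ether under mildly acidic conditions that leave the lactone untouched.

Step 10
Reactants: 12 (3aS,5S,7aS)-5-hydroxy-4,4,7a-trimethylhexahydro-1-benzofuran-2(3H)-one
Product: 13 (3aS,7aS)-4,4,7a-trimethyltetrahydro-1-benzofuran-2,5(3H,4H)-dione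
Conditions: Dess–Martin periodinane, CH2Cl2, rt
Reagents that add atoms: none
Why: Dess–Martin oxidation of the secondary alcohol, to which the lactone and the tertiary C7–O bond are inert.

Step 11
Reactants: 13 (3aS,7aS)-4,4,7a-trimethyltetrahydro-1-benzofuran-2,5(3H,4H)-dione
Product: 14 (3aS,5R,7aS)-5-hydroxy-4,4,7a-trimethylhexahydro-1-benzofuran-2(3H)-one
Conditions: L-Selectride (1.1 equiv), THF, −78 °C; aq. NH4Cl
Reagents that add atoms: none
Why: Ketone reduction with a bulky trialkylborohydride, which in the locked chair should attack C10 from the equatorial direction, as with 4,4-dimethyl-3-keto terpenoid A rings, and so give the axial (R)-alcohol without reducing the lactone at −78 °C.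

Step 12
Reactants: 14 (3aS,5R,7aS)-5-hydroxy-4,4,7a-trimethylhexahydro-1-benzofuran-2(3H)-one
Product: 15 (3aS,5S,7aS)-5-bromo-4,4,7a-trimethylhexahydro-1-benzofuran-2(3H)-one
Conditions: CBr4, P(n-Oct)3, toluene, 70 °C
Reagents that add atoms: carbon tetrabromide, BrC(Br)(Br)Br
Why: Appel bromination, in which bromide displaces the alkoxyphosphonium group by SN2 with inversion and so turns the axial alcohol into the equatorial (S)-bromide; the small trialkylphosphine is chosen for this neopentyl centre.

Step 13
Reactants: 15 (3aS,5S,7aS)-5-bromo-4,4,7a-trimethylhexahydro-1-benzofuran-2(3H)-one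
Product: 16 (3aS,5S,7aS)-5-bromo-4,4,7a-trimethyloctahydro-1-benzofuran-2-ol (lactol, mixture at C2)
Conditions: DIBAL-H (1.1 equiv), CH2Cl2, −78 °C; Rochelle salt
Reagents that add atoms: none
Why: Partial reduction of the lactone to the lactol with DIBAL-H at low temperature, where the stable aluminium hemiacetal prevents over-reduction and the secondary bromide is untouched.

Step 14
Reactants: 16 (3aS,5S,7aS)-5-bromo-4,4,7a-trimethyloctahydro-1-benzofuran-2-ol; 17 ethyltriphenylphosphonium iodide
Product: 19 (1S,2S,4S)-4-bromo-2-[(2Z)-3-iodobut-2-en-1-yl]-1,3,3-trimethylcyclohexan-1-ol, via (1-iodoethyl)triphenylphosphonium iodide 18 (not isolated)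
Conditions: 17, n-BuLi, THF, 0 °C; I2, −78 °C; NaHMDS, −78 → −20 °C; then 16 (pre-treated with NaHMDS, 1 equiv), −78 °C → rt
Reagents that add atoms: iodine, II
Why: Stork–Zhao-type Wittig olefination with the α-iodo ylide, in which the lactol reacts through its open hydroxy-aldehyde (alkoxide) form and kinetically controlled oxaphosphetane formation should give the (Z)-iodoalkene with iodine cis to C5.

Step 15
Reactants: 19 (1S,2S,4S)-4-bromo-2-[(2Z)-3-iodobut-2-en-1-yl]-1,3,3-trimethylcyclohexan-1-ol; 20 trimethylsilylacetylene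
Product: 21 (1S,2S,4S)-4-bromo-1,3,3-trimethyl-2-[(2Z)-3-methyl-5-(trimethylsilyl)pent-2-en-4-yn-1-yl]cyclohexan-1-ol
Conditions: Pd(PPh3)2Cl2 (5 mol%), CuI (10 mol%), Et3N, THF, rt
Reagents that add atoms: none
Why: Sonogashira coupling of the alkenyl iodide with retention of the double-bond geometry; the secondary alkyl bromide does not add to Pd(0) under these conditions.

Step 16
Reactants: 21 (1S,2S,4S)-4-bromo-1,3,3-trimethyl-2-[(2Z)-3-methyl-5-(trimethylsilyl)pent-2-en-4-yn-1-yl]cyclohexan-1-ol
Product: 22 (1S,2S,4S)-4-bromo-1,3,3-trimethyl-2-({(2R,3S)-3-methyl-3-[(trimethylsilyl)ethynyl]oxiran-2-yl}methyl)cyclohexan-1-ol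
Conditions: D-fructose-derived Shi ketone (0.3 equiv), Oxone, K2CO3, Bu4NHSO4, MeCN/DMM/aq. buffer (pH 10.5), 0 °C
Reagents that add atoms: potassium peroxymonosulfate (active component of Oxone), [K+].[O-]S(=O)(=O)OO
Why: Shi epoxidation, in which the chiral dioxirane transfers oxygen through a spiro transition state to one face of the trisubstituted enyne olefin, so that the D-fructose-derived ketone should set C3 and C4 as in the target by catalyst control with the cis relation of C5 and the alkyne retained; alkyne and tertiary alcohol are not oxidised.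

Step 17
Reactants: 22 (1S,2S,4S)-4-bromo-1,3,3-trimethyl-2-({(2R,3S)-3-methyl-3-[(trimethylsilyl)ethynyl]oxiran-2-yl}methyl)cyclohexan-1-ol
Product: 23 (1S,2S,4S)-4-bromo-2-{[(2R,3S)-3-ethynyl-3-methyloxiran-2-yl]methyl}-1,3,3-trimethylcyclohexan-1-ol
Conditions: K2CO3 (cat.), MeOH, 0 °C; Et3N-washed silica
Reagents that add atoms: none
Why: Methoxide-catalysed protodesilylation of the alkynylsilane, a cold and brief treatment that should leave the epoxide and the bromide intact.

Step 18
Reactants: 23 (1S,2S,4S)-4-bromo-2-{[(2R,3S)-3-ethynyl-3-methyloxiran-2-yl]methyl}-1,3,3-trimethylcyclohexan-1-ol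
Product: 24 target CNP0375295.1, (2E,3R,4R,5aS,7S,9aS)-7-bromo-2-(bromomethylidene)-3,4-epoxy-3,6,6,9a-tetramethyldecahydro-1-benzoxepine
Conditions: TBCO, 2,6-di-tert-butyl-4-methylpyridine, CH2Cl2, −40 °C → rt, dark
Reagents that add atoms: 2,4,4,6-tetrabromocyclohexa-2,5-dienone, O=C1C(Br)=CC(Br)(Br)C=C1Br
Why: Electrophilic bromoetherification of the alkynol (7-exo-dig), in which Br+ adds to the terminal carbon C1 and the C7 hydroxyl attacks C2 from the opposite side, so that anti addition should give the (E)-bromomethylidene group; the cis-epoxide and the equatorial C7–O and C6–C5 bonds hold the hydroxyl near C2, and the hindered pyridine keeps the medium free of acid that would open the epoxide.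

Compound list
1 | pent-4-enal | C=CCCC=O | starting material
2 | 1-methoxy-2-methyl-1-(trimethylsilyloxy)prop-1-ene (silyl ketene acetal of methyl isobutyrate, purchased) | COC(=C(C)C)O[Si](C)(C)C | starting material
3 | methyl (3S)-3-hydroxy-2,2-dimethylhept-6-enoate | C=CCC[C@H](O)C(C)(C)C(=O)OC | intermediate
4 | methyl (3S)-3-[(tert-butyldimethylsilyl)oxy]-2,2-dimethylhept-6-enoate | C=CCC[C@H](O[Si](C)(C)C(C)(C)C)C(C)(C)C(=O)OC | intermediate
5 | (3S)-3-[(tert-butyldimethylsilyl)oxy]-2,2-dimethylhept-6-en-1-ol | C=CCC[C@H](O[Si](C)(C)C(C)(C)C)C(C)(C)CO | intermediate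
6 | (3S)-3-[(tert-butyldimethylsilyl)oxy]-2,2-dimethylhept-6-enal | C=CCC[C@H](O[Si](C)(C)C(C)(C)C)C(C)(C)C=O | intermediate
7 | trimethyl phosphonoacetate | COC(=O)CP(=O)(OC)OC | starting material
8 | methyl (2E,5S)-5-[(tert-butyldimethylsilyl)oxy]-4,4-dimethylnona-2,8-dienoate | C=CCC[C@H](O[Si](C)(C)C(C)(C)C)C(C)(C)/C=C/C(=O)OC | intermediate
9 | methyl (2E,5S)-5-[(tert-butyldimethylsilyl)oxy]-4,4-dimethyl-8-oxonon-2-enoate | CC(=O)CC[C@H](O[Si](C)(C)C(C)(C)C)C(C)(C)/C=C/C(=O)OC | intermediate
10 | methyl 2-[(1S,3S,6S)-3-[(tert-butyldimethylsilyl)oxy]-6-hydroxy-2,2,6-trimethylcyclohexyl]acetate | CC1(C)[C@@H](O[Si](C)(C)C(C)(C)C)CC[C@](C)(O)[C@H]1CC(=O)OC | intermediate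
11 | (3aS,5S,7aS)-5-[(tert-butyldimethylsilyl)oxy]-4,4,7a-trimethylhexahydro-1-benzofuran-2(3H)-one (trans-fused lactone) | CC1(C)[C@@H](O[Si](C)(C)C(C)(C)C)CC[C@]2(C)OC(=O)C[C@@H]12 | intermediate
12 | (3aS,5S,7aS)-5-hydroxy-4,4,7a-trimethylhexahydro-1-benzofuran-2(3H)-one (equatorial alcohol) | CC1(C)[C@@H](O)CC[C@]2(C)OC(=O)C[C@@H]12 | intermediate
13 | (3aS,7aS)-4,4,7a-trimethyltetrahydro-1-benzofuran-2,5(3H,4H)-dione | CC1(C)C(=O)CC[C@]2(C)OC(=O)C[C@@H]12 | intermediate
14 | (3aS,5R,7aS)-5-hydroxy-4,4,7a-trimethylhexahydro-1-benzofuran-2(3H)-one (axial alcohol) | CC1(C)[C@H](O)CC[C@]2(C)OC(=O)C[C@@H]12 | intermediate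
15 | (3aS,5S,7aS)-5-bromo-4,4,7a-trimethylhexahydro-1-benzofuran-2(3H)-one (equatorial bromide) | CC1(C)[C@@H](Br)CC[C@]2(C)OC(=O)C[C@@H]12 | intermediate
16 | (3aS,5S,7aS)-5-bromo-4,4,7a-trimethyloctahydro-1-benzofuran-2-ol (lactol, mixture at C2) | CC1(C)[C@@H](Br)CC[C@]2(C)OC(O)C[C@@H]12 | intermediate
17 | ethyltriphenylphosphonium iodide | CC[P+](c1ccccc1)(c1ccccc1)c1ccccc1.[I-] | starting material
18 | (1-iodoethyl)triphenylphosphonium iodide (not isolated) | CC(I)[P+](c1ccccc1)(c1ccccc1)c1ccccc1.[I-] | intermediate
19 | (1S,2S,4S)-4-bromo-2-[(2Z)-3-iodobut-2-en-1-yl]-1,3,3-trimethylcyclohexan-1-ol | CC1(C)[C@@H](Br)CC[C@](C)(O)[C@H]1C/C=C(/C)I | intermediate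
20 | trimethylsilylacetylene | C#C[Si](C)(C)C | starting material
21 | (1S,2S,4S)-4-bromo-1,3,3-trimethyl-2-[(2Z)-3-methyl-5-(trimethylsilyl)pent-2-en-4-yn-1-yl]cyclohexan-1-ol | CC1(C)[C@@H](Br)CC[C@](C)(O)[C@H]1C/C=C(/C)C#C[Si](C)(C)C | intermediate
22 | (1S,2S,4S)-4-bromo-1,3,3-trimethyl-2-({(2R,3S)-3-methyl-3-[(trimethylsilyl)ethynyl]oxiran-2-yl}methyl)cyclohexan-1-ol | CC1(C)[C@@H](Br)CC[C@](C)(O)[C@H]1C[C@H]2O[C@@]2(C)C#C[Si](C)(C)C | intermediate
23 | (1S,2S,4S)-4-bromo-2-{[(2R,3S)-3-ethynyl-3-methyloxiran-2-yl]methyl}-1,3,3-trimethylcyclohexan-1-ol | CC1(C)[C@@H](Br)CC[C@](C)(O)[C@H]1C[C@H]2O[C@@]2(C)C#C | intermediate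
24 | CNP0375295.1, (2E,3R,4R,5aS,7S,9aS)-7-bromo-2-(bromomethylidene)-3,4-epoxy-3,6,6,9a-tetramethyldecahydro-1-benzoxepine (1E,3R,4R,6S,7S,10S in the numbering used here) | CC1(C)[C@@H](Br)CC[C@]2(C)O/C(=C/Br)[C@]3(C)O[C@@H]3C[C@@H]12 | target

Total step count: 18.
Longest linear sequence: 18 steps (1 and 2 to 24); the route is fully linear and all other inputs are purchased.

Steps most likely to fail, in order of concern:

Step 18 (bromoetherification). The bromine(I) source may be consumed at the terminal C–H (bromoalkyne formation), or the C7 hydroxyl may open the epoxide at C4 (5-exo) before it reaches the activated alkyne, so that the seven-membered ring does not close. The fallback sets out from 23 and separates C–O from C–Br bond formation. Anti-oxymercuration of the alkyne (Hg(O2CCF3)2, 2,6-di-tert-butyl-4-methylpyridine, CH2Cl2, 0 °C, then aq. NaCl) should close the oxepane 7-exo-dig and give the (E)-vinylmercuric chloride F7, with oxygen and mercury trans. Bromodemercuration with retention (NBS, pyridine/CH2Cl2, −20 °C) then comes back to the route at 24.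

Step 7 (key cyclization). The ketyl or the enoate may be reduced without ring closure, or the two chair transition states (C10 silyloxy group equatorial or axial) may be discriminated poorly, leaving too little of the needed diastereomer. The fallback sets out from 8 and closes the same C6–C7 bond by two-electron chemistry through a closed, metal-bound transition state. DIBAL-H (CH2Cl2, −78 °C) should give allylic alcohol F1, and acetylation (Ac2O, pyridine, DMAP) the allylic acetate F2. Tsuji–Wacker oxidation should give keto acetate F3. Palladium-catalysed umpolung allylation (Pd(PPh3)4, Et2Zn, THF) converts the allyl acetate into an allylzinc species that adds through its γ-carbon C6 to the C7 ketone, giving vinyl carbinol F4; its relative configuration would have to be confirmed. Hydroboration–oxidation (9-BBN, then NaBO3) gives diol F5, and TEMPO/PhI(OAc)2 oxidises the primary alcohol through the lactol to the lactone, coming back to the route at 11.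

Step 12 (invertive bromination). The activated axial oxygen may leave by E2 toward the anti-periplanar C9–H or with a 1,2-methyl shift from C11 instead of being displaced, because the SN2 path is neopentyl. The fallback sets out from 14 and separates activation from displacement. ClCH2SO2Cl and pyridine (CH2Cl2, 0 °C) give the chloromethanesulfonate F6, a sulfonate that needs no basic phosphorus intermediates. LiBr in DMPU (40–60 °C) then displaces it with inversion and comes back to the route at 15.

Further compounds
F1 | step 7 | (2E,5S)-5-[(tert-butyldimethylsilyl)oxy]-4,4-dimethylnona-2,8-dien-1-ol | C=CCC[C@H](O[Si](C)(C)C(C)(C)C)C(C)(C)/C=C/CO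
F2 | step 7 | (2E,5S)-5-[(tert-butyldimethylsilyl)oxy]-4,4-dimethylnona-2,8-dien-1-yl acetate | C=CCC[C@H](O[Si](C)(C)C(C)(C)C)C(C)(C)/C=C/COC(C)=O
F3 | step 7 | (2E,5S)-5-[(tert-butyldimethylsilyl)oxy]-4,4-dimethyl-8-oxonon-2-en-1-yl acetate | CC(=O)CC[C@H](O[Si](C)(C)C(C)(C)C)C(C)(C)/C=C/COC(C)=O
F4 | step 7 | (1S,2S,4S)-4-[(tert-butyldimethylsilyl)oxy]-2-ethenyl-1,3,3-trimethylcyclohexan-1-ol | CC1(C)[C@@H](O[Si](C)(C)C(C)(C)C)CC[C@](C)(O)[C@H]1C=C
F5 | step 7 | (1S,2S,4S)-4-[(tert-butyldimethylsilyl)oxy]-2-(2-hydroxyethyl)-1,3,3-trimethylcyclohexan-1-ol | CC1(C)[C@@H](O[Si](C)(C)C(C)(C)C)CC[C@](C)(O)[C@H]1CCO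
F6 | step 12 | (3aS,5R,7aS)-4,4,7a-trimethyl-2-oxooctahydro-1-benzofuran-5-yl chloromethanesulfonate | CC1(C)[C@H](OS(=O)(=O)CCl)CC[C@]2(C)OC(=O)C[C@@H]12
F7 | step 18 | (E)-(chloromercurio)methylidene analogue of 24 (HgCl in place of the vinylic bromine) | CC1(C)[C@@H](Br)CC[C@]2(C)O/C(=C/[Hg]Cl)[C@]3(C)O[C@@H]3C[C@@H]12
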